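## Retrosynthetic overview
1. The (3S)-isoflavan comes from the fully decorated, unprotected 2'-hydroxyisoflavone. One flask delivers hydride to C2, to C4=O and to the C4 quinone methide. The ketone reduction runs as a dynamic kinetic resolution and sets C3. A pterocarpan furan ring closes and reopens on the way.
2. The isoflavone comes from a chalcone epoxide by a 1,2-shift to the 2-aryl-3-oxopropanal. Ring C closes as the 2-hydroxyisoflavanone, which then dehydrates.
3. The chalcone epoxide comes from the MOM-protected 3-prenylresacetophenone and the MOM-protected chromene aldehyde. The steps are a Claisen–Schmidt condensation and a nucleophilic epoxidation that ignores both electron-rich olefins.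
4. The chromene aldehyde comes from 2,4-dihydroxybenzaldehyde and prenal (ortho-quinone methide, oxa-6π closure). The prenyl ketone comes from 2,4-dihydroxyacetophenone and prenyl bromide.
5. Ring order: chromene ring D, then pyranone ring C, then the transient furan ring (opened again), then the saturated ring C of the target.

Assumption: the SMILES is read as (3S) (C2 > aryl > C4 > H), the spatial arrangement of (S)-equol. The sense of induction follows the usual rule that the (S,S)-TsDPEN ruthenium catalyst gives the (S)-benzylic alcohol.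

## Route

Step 1
Reactants: 1 2,4-dihydroxybenzaldehyde; 2 3-methylbut-2-enal (prenal)
Product: 4 5-hydroxy-2,2-dimethyl-2H-chromene-6-carbaldehyde, via ortho-quinone methide 3 (not isolated)
Conditions: ethylenediammonium diacetate (10 mol%), xylene, reflux, 8 h
Reagents that add atoms: none
Why: Knoevenagel-type condensation at C3 of 1, the carbon between the two oxygens, gives ortho-quinone methide 3, and its oxa-6π electrocyclisation through the non-chelated 4-oxygen closes the chromene as in the oxidative cyclisation of an ortho-prenylphenol, while the 2-OH stays hydrogen-bonded to the aldehyde; no stereocentre is formed.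

Step 2
Reactants: 4 5-hydroxy-2,2-dimethyl-2H-chromene-6-carbaldehyde
Product: 5 5-(methoxymethoxy)-2,2-dimethyl-2H-chromene-6-carbaldehyde
Conditions: NaH (1.3 equiv), MOMCl (1.3 equiv), DMF, 0 °C to rt
Reagents that add atoms: chloromethyl methyl ether (MOMCl), COCCl
Why: Williamson-type O-alkylation of the sodium phenoxide breaks the chelate and masks the phenol that would otherwise deactivate the aldehyde and later open the epoxide through an ortho-quinone methide.

Step 3
Reactants: 6 2,4-dihydroxyacetophenone; 7 1-bromo-3-methylbut-2-ene (prenyl bromide)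
Product: 8 1-[2,4-dihydroxy-3-(3-methylbut-2-enyl)phenyl]ethanone
Conditions: KOH (1.1 equiv), H2O, 0 °C to rt, 12 h; chromatography
Reagents that add atoms: none
Why: phenolate C-alkylation in water, where hydrogen bonding shields the oxygens, places the prenyl cation equivalent on the doubly activated C3 between the two oxygens as an aromatic prenyltransferase does, and the minor 5-prenyl and O-prenyl isomers are separated.

Step 4
Reactants: 8 1-[2,4-dihydroxy-3-(3-methylbut-2-enyl)phenyl]ethanone
Product: 9 1-[2,4-bis(methoxymethoxy)-3-(3-methylbut-2-enyl)phenyl]ethanone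
Conditions: NaH (2.3 equiv), MOMCl (2.4 equiv), DMF, 0 °C to rt
Reagents that add atoms: chloromethyl methyl ether (MOMCl), COCCl
Why: double Williamson-type O-alkylation works because both phenols are far more acidic than the methyl ketone; masking the 2-OH blocks Algar–Flynn–Oyamada chemistry in step 5, and masking the 4-OH keeps the enone electrophilic.

Step 5
Reactants: 5 5-(methoxymethoxy)-2,2-dimethyl-2H-chromene-6-carbaldehyde; 9 1-[2,4-bis(methoxymethoxy)-3-(3-methylbut-2-enyl)phenyl]ethanone
Product: 11 racemic trans-[2,4-bis(methoxymethoxy)-3-(3-methylbut-2-enyl)phenyl]{3-[5-(methoxymethoxy)-2,2-dimethyl-2H-chromen-6-yl]oxiran-2-yl}methanone, via chalcone 10 (not isolated)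
Conditions: KOH, EtOH/THF, rt, 24 h; then 30% H2O2 (6 equiv), 0 °C to rt; extractive work-up, used crude
Reagents that add atoms: hydrogen peroxide, OO
Why: Claisen–Schmidt condensation gives (E)-chalcone 10, and the Weitz–Scheffer epoxidation by hydroperoxide anion attacks only the electron-poor enone, so the prenyl and chromene olefins that electrophilic oxidants such as Tl(NO3)3 or PhI(OAc)2 would destroy survive; the trans-epoxide is racemic, which does not matter because both its stereocentres are erased in step 6.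

Step 6
Reactants: 11 racemic trans-chalcone epoxide
Product: 15 7-hydroxy-3-(5-hydroxy-2,2-dimethyl-2H-chromen-6-yl)-8-(3-methylbut-2-enyl)-4H-chromen-4-one, via formyl ketone 12 (not isolated), via 2-hydroxyisoflavanone 13 (not isolated), via bis-MOM isoflavone 14 (not isolated)
Conditions: BF3·OEt2 (30 mol%), CH2Cl2, −40 to 0 °C, 30 min; then MeOH, conc. HCl (cat.), rt 2 h, then 50 °C 3 h
Reagents that add atoms: none
Why: Lewis-acid opening at the dialkoxybenzylic carbon triggers the Meinwald-type 1,2-aroyl shift of chalcone epoxides and gives the 1,2-diaryl skeleton of the biosynthetic aryl migration as formyl ketone 12; acid methanolysis then frees the carbonyl-chelated phenol first, ring C closes as 2-hydroxyisoflavanone 13 and dehydrates to 14 before the ring B phenol exists, which avoids 3-aroylbenzofuran formation, and warming removes the last two MOM groups while the deactivated 7-OH leaves the prenyl group alone; no stereocentre remains.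

Step 7
Reactants: 15 7-hydroxy-3-(5-hydroxy-2,2-dimethyl-2H-chromen-6-yl)-8-(3-methylbut-2-enyl)-4H-chromen-4-one
Product: 20 (3S)-3-(5-hydroxy-2,2-dimethyl-2H-chromen-6-yl)-8-(3-methylbut-2-en-1-yl)-3,4-dihydro-2H-chromen-7-ol, via isoflavanone 16 (not isolated), via cis-isoflavan-4-ol 17 (not isolated), via para-quinone methide 18 (not isolated), via pterocarpan 19 (not isolated)
Conditions: RuCl[(S,S)-TsDPEN](p-cymene) (3 mol%), HCO2H/Et3N 5:2, EtOAc, 40 °C, 24 h; evaporate; then NaBH4 (6 equiv), 1 M NaOH/i-PrOH 1:1, 65 °C, Ar; NH4Cl work-up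
Reagents that add atoms: none
Why: Proposed new method: the bifunctional Ru–H adds hydride to C2 of the chromone, isoflavanone 16 racemises through its enol, and the (S,S)-catalyst reduces only the (3S)-ketone to the (4S)-alcohol (dynamic kinetic resolution to cis-17, which fixes C3 as S); in hot alkaline borohydride the 7-phenoxide expels the C4 oxygen to give para-quinone methide 18, which the 2'-phenoxide traps reversibly as pterocarpan 19 and hydride traps irreversibly at C4, so all material drains to 20 without touching C3 or either olefin; the closest known reaction types are the asymmetric transfer hydrogenation of isoflavones to cis-isoflavan-4-ols and the borohydride hydrogenolysis of para-hydroxybenzyl alcohols in aqueous alkali.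

## Compound list
1 | 2,4-dihydroxybenzaldehyde | O=Cc1ccc(O)cc1O | starting material
2 | 3-methylbut-2-enal (prenal) | CC(C)=CC=O | starting material
3 | 2-hydroxy-3-(3-methylbut-2-en-1-ylidene)-4-oxocyclohexa-1,5-diene-1-carbaldehyde (transient ortho-quinone methide) | O=C1C=CC(C=O)=C(O)/C1=C/C=C(C)C | intermediate
4 | 5-hydroxy-2,2-dimethyl-2H-chromene-6-carbaldehyde | CC1(C)C=Cc2c(O1)ccc(C=O)c2O | intermediate
5 | 5-(methoxymethoxy)-2,2-dimethyl-2H-chromene-6-carbaldehyde | CC1(C)C=Cc2c(O1)ccc(C=O)c2OCOC | intermediate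
6 | 2,4-dihydroxyacetophenone | CC(=O)c1ccc(O)cc1O | starting material
7 | 1-bromo-3-methylbut-2-ene (prenyl bromide) | CC(C)=CCBr | starting material
8 | 1-[2,4-dihydroxy-3-(3-methylbut-2-enyl)phenyl]ethanone | CC(=O)c1ccc(O)c(CC=C(C)C)c1O | intermediate
9 | 1-[2,4-bis(methoxymethoxy)-3-(3-methylbut-2-enyl)phenyl]ethanone | CC(=O)c1ccc(OCOC)c(CC=C(C)C)c1OCOC | intermediate
10 | (E)-1-[2,4-bis(methoxymethoxy)-3-(3-methylbut-2-enyl)phenyl]-3-[5-(methoxymethoxy)-2,2-dimethyl-2H-chromen-6-yl]prop-2-en-1-one (chalcone, transient) | O=C(/C=C/c1ccc2c(c1OCOC)C=CC(C)(C)O2)c1ccc(OCOC)c(CC=C(C)C)c1OCOC | intermediate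
11 | trans-chalcone epoxide of 10 (racemic, one enantiomer drawn) | O=C(c1ccc(OCOC)c(CC=C(C)C)c1OCOC)[C@H]1O[C@@H]1c1ccc2c(c1OCOC)C=CC(C)(C)O2 | intermediate
12 | 3-[2,4-bis(methoxymethoxy)-3-(3-methylbut-2-enyl)phenyl]-2-[5-(methoxymethoxy)-2,2-dimethyl-2H-chromen-6-yl]-3-oxopropanal (transient, centre labile) | O=CC(c1ccc2c(c1OCOC)C=CC(C)(C)O2)C(=O)c1ccc(OCOC)c(CC=C(C)C)c1OCOC | intermediate
13 | 2-hydroxy-7-(methoxymethoxy)-3-[5-(methoxymethoxy)-2,2-dimethyl-2H-chromen-6-yl]-8-(3-methylbut-2-enyl)chroman-4-one (transient, isomer mixture) | OC1Oc2c(CC=C(C)C)c(OCOC)ccc2C(=O)C1c1ccc2c(c1OCOC)C=CC(C)(C)O2 | intermediate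
14 | 7-(methoxymethoxy)-3-[5-(methoxymethoxy)-2,2-dimethyl-2H-chromen-6-yl]-8-(3-methylbut-2-enyl)-4H-chromen-4-one (transient) | CC(C)=CCc1c(OCOC)ccc2c1OC=C(c1ccc3c(c1OCOC)C=CC(C)(C)O3)C2=O | intermediate
15 | 7-hydroxy-3-(5-hydroxy-2,2-dimethyl-2H-chromen-6-yl)-8-(3-methylbut-2-enyl)-4H-chromen-4-one | CC(C)=CCc1c(O)ccc2c1OC=C(c1ccc3c(c1O)C=CC(C)(C)O3)C2=O | intermediate
16 | 7-hydroxy-3-(5-hydroxy-2,2-dimethyl-2H-chromen-6-yl)-8-(3-methylbut-2-enyl)chroman-4-one (transient, C3 racemising) | CC(C)=CCc1c(O)ccc2c1OCC(c1ccc3c(c1O)C=CC(C)(C)O3)C2=O | intermediate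
17 | (3S,4S)-3-(5-hydroxy-2,2-dimethyl-2H-chromen-6-yl)-8-(3-methylbut-2-enyl)chroman-4,7-diol (cis, transient) | CC(C)=CCc1c(O)ccc2c1OC[C@H](c1ccc3c(c1O)C=CC(C)(C)O3)[C@@H]2O | intermediate
18 | (3S)-3-(5-hydroxy-2,2-dimethyl-2H-chromen-6-yl)-8-(3-methylbut-2-enyl)-2,3-dihydro-7H-chromen-7-one (transient para-quinone methide) | CC(C)=CCC1=C2OC[C@H](c3ccc4c(c3O)C=CC(C)(C)O4)C=C2C=CC1=O | intermediate
19 | (6aS,11aS)-3-hydroxy-4-(3-methylbut-2-enyl)pterocarpan carrying the 2,2-dimethylpyran ring fused at C9(O)/C10 (cis-fused, transient) | CC(C)=CCc1c(O)ccc2c1OC[C@@H]3c4ccc5c(c4O[C@H]23)C=CC(C)(C)O5 | intermediate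
20 | (3S)-3-(5-hydroxy-2,2-dimethyl-2H-chromen-6-yl)-8-(3-methylbut-2-en-1-yl)-3,4-dihydro-2H-chromen-7-ol | CC(C)=CCc1c(O)ccc2c1OC[C@H](c1ccc3c(c1O)C=CC(C)(C)O3)C2 | target

## Count and risks
Total steps: 7. Longest linear sequence: 5 (steps 1, 2, 5, 6, 7, or steps 3, 4, 5, 6, 7).

**Step 7 (highest risk).**
- The free 7-OH may slow the conjugate reduction.
- Quinone methide 18 may tautomerise to the achiral isoflav-3-ene before hydride arrives.

The fallback sets out from 14 and comes back at 20. Step 6 is stopped at the room-temperature stage and 14 is isolated. The same transfer hydrogenation gives the protected (3S,4S)-cis-isoflavan-4-ol F1. Ionic hydrogenation (Et3SiH, BF3·OEt2, CH2Cl2, −78 °C) through the para-alkoxybenzyl cation gives the protected (3S)-isoflavan F2. No free phenol sits next to the prenyl group at this point. Brief methanolysis with pyridinium p-toluenesulfonate at 40 °C then gives 20.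

**Step 6.**
- The benzylic cation may shed the ortho MOM group or undergo a hydride shift instead of the aroyl shift.
- Early loss of the ring B MOM would divert 12 to a 3-aroylbenzofuran.

The fallback sets out from 10 (isolated by leaving out H2O2 in step 5) and comes back at 14.
- Catalytic p-TsOH in MeOH at 0 °C removes only the carbonyl-chelated MOM and gives the 2'-hydroxychalcone F3.
- Cold alkaline H2O2 (Algar–Flynn–Oyamada conditions, stopped early) closes ring C first and gives the racemic trans-3-hydroxyflavanone F4.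
- Tf2O/2,6-lutidine at −78 °C gives the triflate F5.
- On warming in (CF3)2CHOH, F5 loses triflate with anchimeric help from the electron-rich 2-aryl group. This is a true C2-to-C3 aryl shift on the flavanone skeleton.
- The C2 oxocarbenium ion loses H3 to give 14, which the warm HCl/MeOH stage converts to 15.

**Step 3.** Direct C-prenylation is low-yielding and gives regioisomers. The fallback sets out from 6 and comes back at 8. Pd(PPh3)4-catalysed O-alkylation of the non-chelated 4-OH with tert-butyl 2-methylbut-3-en-2-yl carbonate gives the 1,1-dimethylallyl ether F6. An aromatic Claisen rearrangement (N,N-diethylaniline, 140 °C) delivers the inverted allyl unit as a prenyl group to C3. That ortho position is favoured by bond fixation in the chelated ring, and the product is 8.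

## Further compounds
F1 | step 7 | (3S,4S)-7-(methoxymethoxy)-3-[5-(methoxymethoxy)-2,2-dimethyl-2H-chromen-6-yl]-8-(3-methylbut-2-enyl)chroman-4-ol | CC(C)=CCc1c(OCOC)ccc2c1OC[C@H](c1ccc3c(c1OCOC)C=CC(C)(C)O3)[C@@H]2O
F2 | step 7 | (3S)-7-(methoxymethoxy)-3-[5-(methoxymethoxy)-2,2-dimethyl-2H-chromen-6-yl]-8-(3-methylbut-2-enyl)chroman | CC(C)=CCc1c(OCOC)ccc2c1OC[C@H](c1ccc3c(c1OCOC)C=CC(C)(C)O3)C2
F3 | step 6 | (E)-1-[2-hydroxy-4-(methoxymethoxy)-3-(3-methylbut-2-enyl)phenyl]-3-[5-(methoxymethoxy)-2,2-dimethyl-2H-chromen-6-yl]prop-2-en-1-one | O=C(/C=C/c1ccc2c(c1OCOC)C=CC(C)(C)O2)c1ccc(OCOC)c(CC=C(C)C)c1O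
F4 | step 6 | trans-3-hydroxy-7-(methoxymethoxy)-2-[5-(methoxymethoxy)-2,2-dimethyl-2H-chromen-6-yl]-8-(3-methylbut-2-enyl)chroman-4-one (racemic, one enantiomer drawn) | O=C1c2ccc(OCOC)c(CC=C(C)C)c2O[C@H](c2ccc3c(c2OCOC)C=CC(C)(C)O3)[C@H]1O
F5 | step 6 | 3-O-trifluoromethanesulfonate of F4 (racemic, one enantiomer drawn) | O=C1c2ccc(OCOC)c(CC=C(C)C)c2O[C@H](c2ccc3c(c2OCOC)C=CC(C)(C)O3)[C@H]1OS(=O)(=O)C(F)(F)F
F6 | step 3 | 1-[2-hydroxy-4-(2-methylbut-3-en-2-yloxy)phenyl]ethanone | CC(=O)c1ccc(OC(C)(C)C=C)cc1O
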